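**Plan** (labdane numbering: ring A = C1–C5 and C10; ring B = C5–C10; C17 = exocyclic CH2; C18/C19 on C4; C20 on C10; chain C11–C16)
- **Cuts:** first the O-acetyl group and C2–H (back to a 2-ketone), then C8=C17 (Wittig), then C3–C4 of ring A, and last C9–C11 and C10–C1.
- **Enabling feature:** ring B carries C4 on C5 and, para to C5, C8. With C8 as a ketone, C7 is an enolate position and C4 a tertiary-cation position. An extra C4–C7 bond (a cyclobutane that is not in the target) is therefore a strain-loaded push–pull bond. Ring B plus C4, that bond and C20 on C10 is exactly (+)-verbenone.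
- **Forward order:** ring B is present from the start inside the bicycle. C1–C3 go onto C10 by conjugate allylation. The finished C11–C16 chain goes onto C9 by alkylation, since only C9 can enolise. The allyl group becomes a C2 enol silane. Ring A closes last, when the C4–C7 bond is traded for C3–C4.
- **Stereochemistry:** C5 comes from verbenone and C10 from attack anti to the CMe2 bridge; these two fix the trans fusion. C9 is set by equilibration next to the C8 ketone. C2 is set by hydride attack from the α face, the β face being blocked by axial C19 and C20. C13 comes from methyl hydrogen (R)-3-methylglutarate.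

Key step: step 7

Assumption: (1R,5R)-(+)-verbenone 4 and methyl hydrogen (R)-3-methylglutarate 1 are taken as purchasable in high enantiomeric purity; the C9 configuration of 7–12 is of no consequence because C9 is equilibrated in step 8.

Step 1
Reactants: 1 methyl hydrogen (R)-3-methylglutarate
Product: 2 methyl (3R)-5-hydroxy-3-methylpentanoate
Conditions: BH3·SMe2 (1.1 equiv), THF, −10 → 0 °C; H2O quench, cold neutral work-up
Reagents that add atoms: none
Why: Borane reduces the free acid through its acyloxyborane much faster than the methyl ester (chemoselective acid reduction), C13 is untouched, and 2 is used at once to forestall lactonisation.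

Step 2
Reactants: 2 methyl (3R)-5-hydroxy-3-methylpentanoate
Product: 3 methyl (3S)-5-iodo-3-methylpentanoate
Conditions: I2, PPh3, imidazole, CH2Cl2, 0 °C
Reagents that add atoms: iodine, II
Why: Appel-type iodination of a primary alcohol through the alkoxyphosphonium salt runs under neutral conditions that spare the ester and C13 (only the descriptor changes, by priority).

Step 3
Reactants: 4 (1R,5R)-(+)-verbenone
Product: 5 allylated enol silane
Conditions: allylMgBr (1.5 equiv), CuBr·SMe2 (1.5 equiv), TMSCl (3 equiv), THF, −78 °C; Et3N, cold aq NaHCO3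
Reagents that add atoms: allylmagnesium bromide, C=CC[Mg]Br; chlorotrimethylsilane, C[Si](C)(C)Cl
Why: In this TMSCl-accelerated conjugate addition of an allylcopper reagent to a β,β-disubstituted enone, the nucleophile reaches C10 from the CH2-bridge face, anti to the CMe2 bridge, which sets C10 with C1 trans to C4 on ring B, and the enolate is fixed as the C8=C9 enol silane.

Step 4
Reactants: 5 allylated enol silane; 3 methyl (3S)-5-iodo-3-methylpentanoate
Product: 7 alkylated keto ester, via lithium enolate 6 (not isolated)
Conditions: MeLi (1.0 equiv), THF, 0 °C; then DMPU and 3, −78 °C → rt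
Reagents that add atoms: none
Why: Cleavage of the enol silane with MeLi gives the only possible enolate (a bridgehead enolate at C7 is geometrically impossible), and its SN2 alkylation by the primary iodide joins C9 to C11 from the face anti to the CMe2 bridge, giving the C9 epimer that step 8 corrects.

Step 5
Reactants: 7 alkylated keto ester
Product: 8 diketo ester
Conditions: PdCl2 (10 mol %), CuCl (1 equiv), O2 (1 atm), DMF/H2O 7:1, rt
Reagents that add atoms: water, O
Why: Wacker oxidation of the only alkene, a terminal allyl group on a quaternary carbon, gives the methyl ketone (C2=O, C3H3) with Markovnikov selectivity and leaves the ketone, ester and cyclobutane alone.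

Step 6
Reactants: 8 diketo ester
Product: 10 terminal enol silane, via lithium enolate 9 (not isolated)
Conditions: LiN(i-Pr)2 (LDA, 1.1 equiv) and TMSCl (3 equiv) premixed, THF, −78 °C, slow addition of 8; Et3N, cold aq NaHCO3
Reagents that add atoms: chlorotrimethylsilane, C[Si](C)(C)Cl
Why: Kinetic enolisation takes the unhindered C3 methyl proton rather than the neopentylic C1–H, the tertiary C9–H or the less acidic ester α-H, and the internal TMSCl quench traps the enolate on oxygen before it can add to the C8 ketone.

Step 7
Reactants: 10 terminal enol silane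
Product: 12 trans-decalin 2-ketone 8-enol silane, via ring-opened tertiary cation 11 (not isolated)
Conditions: HNTf2 (10 mol %, gives TMSNTf2 in situ), CH2Cl2 (0.005 M), −78 → −20 °C; Et3N quench; 12 used crude
Reagents that add atoms: none
Why: Proposed new method: TMSNTf2 silylates the C8 carbonyl oxygen, the strained C4–C7 bond (α to C8 and ending at a tertiary carbon) ionises to the C7=C8 enol silane and the C4 cation 11, ring B flips so that the trans-disposed C4 and C1 arms become diequatorial, C3 of the pendant enol silane attacks C4, and the C2 silyloxocarbenium ion hands its silyl group to the next molecule, so the step is a catalytic isomerisation. The closest known reaction types are the Lewis-acid opening of 4-arylnopinones, in which a phenol oxygen on the C4 substituent captures the same cation to give a trans-fused pyran, and the Lewis-acid α-tert-alkylation of silyl enol ethers with tertiary halides, whereas their merger with a carbon nucleophile on this bicycle is new. Ring A closes in the 6-endo-trig mode with respect to the C2=C3 bond through a chair while the four-membered ring is lost. No new stereocentre is formed: the trans fusion follows from C5 (from 4) and C10 (step 3) because only the diequatorial conformer can bridge, C4 becomes the gem-dimethyl quaternary carbon, and the C7 stereocentre is erased. The step needs C- over O-alkylation (secured by the silyl group on the C2 oxygen), capture faster than proton loss from the cation (non-basic NTf2 anion, low temperature, six-ring closure), and fragmentation in preference to Mukaiyama aldol addition of C3 to C8 (that bridged adduct is crowded and can revert, whereas loss of cyclobutane strain and of the C19/C20 methyl clash makes fragmentation irreversible). The silyl shift leaves C2 as a free ketone and C8 masked, which is the differentiation used in steps 8 and 9.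

Step 8
Reactants: 12 trans-decalin 2-ketone 8-enol silane
Product: 14 2β-hydroxy 8-ketone, via lithium 2β-alkoxide 13 (not isolated)
Conditions: LiBH(s-Bu)3 (L-Selectride, 1.2 equiv), THF, −78 °C; then MeOH, NaOMe (0.3 equiv), −78 °C → rt; aq NH4Cl
Reagents that add atoms: none
Why: The bulky hydride can reach C2=O only from the α face (equatorial trajectory) because axial C19 and C20 close the β face, which gives the axial 2β-alcohol while C8 is masked and the ester is inert, after which methanolysis frees the C8 ketone and methoxide equilibrates C9 to the equatorial (β) side chain.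

Step 9
Reactants: 14 2β-hydroxy 8-ketone
Product: 15 methyl 2β-hydroxylabd-8(17)-en-15-oate
Conditions: Ph3PCH3Br (5 equiv), KOt-Bu (4.8 equiv), toluene, rt → 60 °C
Reagents that add atoms: methyltriphenylphosphonium bromide, C[P+](c1ccccc1)(c1ccccc1)c1ccccc1.[Br-]
Why: Wittig methylenation of the hindered C8 ketone is the standard entry to the 8(17)-ene; excess ylide covers the free hydroxyl, the ester is much less reactive than the ketone, and C9 already holds its thermodynamic configuration.

Step 10
Reactants: 15 methyl 2β-hydroxylabd-8(17)-en-15-oate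
Product: 16 2β-hydroxylabd-8(17)-en-15-oic acid
Conditions: LiOH, THF/MeOH/H2O, rt; 1 M HCl to pH 3
Reagents that add atoms: lithium hydroxide, [Li+].[OH-]
Why: Saponification of the unhindered methyl ester is done before the acetate is installed, so that no ester-versus-acetate selectivity is needed, and C13 is not epimerisable.

Step 11
Reactants: 16 2β-hydroxylabd-8(17)-en-15-oic acid
Product: 18 2β-acetoxylabd-8(17)-en-15-oic acid (target), via C15 acetic mixed anhydride 17 (not isolated)
Conditions: Ac2O (5 equiv), DMAP (0.2 equiv), pyridine, rt → 40 °C; then H2O, rt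
Reagents that add atoms: acetic anhydride, CC(=O)OC(C)=O
Why: DMAP-catalysed acylation acetylates the hindered axial 2β-alcohol with retention, and the mixed anhydride formed at C15 is cleaved at its acetyl carbonyl by water on work-up.

**Compound list**
1 | methyl hydrogen (R)-3-methylglutarate, (3R)-5-methoxy-3-methyl-5-oxopentanoic acid | OC(=O)C[C@@H](C)CC(=O)OC | starting material
2 | methyl (3R)-5-hydroxy-3-methylpentanoate | OCC[C@@H](C)CC(=O)OC | intermediate
3 | methyl (3S)-5-iodo-3-methylpentanoate | ICC[C@@H](C)CC(=O)OC | intermediate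
4 | (1R,5R)-(+)-verbenone, 4,6,6-trimethylbicyclo[3.1.1]hept-3-en-2-one | CC1=CC(=O)[C@@H]2C[C@H]1C2(C)C | starting material
5 | (1R,4S,5S)-4-allyl-4,6,6-trimethyl-2-(trimethylsilyloxy)bicyclo[3.1.1]hept-2-ene, allyl anti to the CMe2 bridge | C[C@@]1(CC=C)C=C(O[Si](C)(C)C)[C@@H]2C[C@H]1C2(C)C | intermediate
6 | lithium C8=C9 enolate of 4-allyl-4,6,6-trimethylbicyclo[3.1.1]heptan-2-one (configuration as in 5) | C[C@@]1(CC=C)C=C([O-])[C@@H]2C[C@H]1C2(C)C.[Li+] | intermediate
7 | methyl (3R)-5-[(1R,3S,4S,5S)-4-allyl-4,6,6-trimethyl-2-oxobicyclo[3.1.1]heptan-3-yl]-3-methylpentanoate | C[C@@]1(CC=C)[C@H](CC[C@@H](C)CC(=O)OC)C(=O)[C@@H]2C[C@H]1C2(C)C | intermediate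
8 | methyl (3R)-3-methyl-5-[(1R,3S,4S,5S)-4,6,6-trimethyl-2-oxo-4-(2-oxopropyl)bicyclo[3.1.1]heptan-3-yl]pentanoate | C[C@@]1(CC(C)=O)[C@H](CC[C@@H](C)CC(=O)OC)C(=O)[C@@H]2C[C@H]1C2(C)C | intermediate
9 | terminal (C3) lithium enolate of 8 | C[C@@]1(CC(=C)[O-])[C@H](CC[C@@H](C)CC(=O)OC)C(=O)[C@@H]2C[C@H]1C2(C)C.[Li+] | intermediate
10 | methyl (3R)-3-methyl-5-[(1R,3S,4S,5S)-4,6,6-trimethyl-2-oxo-4-(2-trimethylsilyloxyallyl)bicyclo[3.1.1]heptan-3-yl]pentanoate | C[C@@]1(CC(=C)O[Si](C)(C)C)[C@H](CC[C@@H](C)CC(=O)OC)C(=O)[C@@H]2C[C@H]1C2(C)C | intermediate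
11 | ring-opened C4 cation (monocyclic C7=C8 enol silane; 2-propyl cation on C5 trans to the 2-silyloxyallyl arm on C10), NTf2 salt | C[Si](C)(C)OC1=CC[C@@H]([C+](C)C)[C@](C)(CC(=C)O[Si](C)(C)C)[C@@H]1CC[C@@H](C)CC(=O)OC.FC(F)(F)S(=O)(=O)[N-]S(=O)(=O)C(F)(F)F | intermediate
12 | methyl (13R)-2-oxo-8-trimethylsilyloxy-17-nor-9-epi-labd-7-en-15-oate (trans-decalin, 5α-H, 10β-Me, side chain on C9 α and axial) | C[Si](C)(C)OC1=CC[C@H]2C(C)(C)CC(=O)C[C@]2(C)[C@@H]1CC[C@@H](C)CC(=O)OC | intermediate
13 | lithium 2β-alkoxide of methyl (13R)-2β-hydroxy-8-trimethylsilyloxy-17-nor-9-epi-labd-7-en-15-oate | C[Si](C)(C)OC1=CC[C@H]2C(C)(C)C[C@@H]([O-])C[C@]2(C)[C@@H]1CC[C@@H](C)CC(=O)OC.[Li+] | intermediate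
14 | methyl (13R)-2β-hydroxy-8-oxo-17-norlabdan-15-oate (5α-H, 9α-H, 10β-Me) | O=C1CC[C@H]2C(C)(C)C[C@@H](O)C[C@]2(C)[C@H]1CC[C@@H](C)CC(=O)OC | intermediate
15 | methyl (13R)-2β-hydroxylabd-8(17)-en-15-oate | C=C1CC[C@H]2C(C)(C)C[C@@H](O)C[C@]2(C)[C@H]1CC[C@@H](C)CC(=O)OC | intermediate
16 | (13R)-2β-hydroxylabd-8(17)-en-15-oic acid | C=C1CC[C@H]2C(C)(C)C[C@@H](O)C[C@]2(C)[C@H]1CC[C@@H](C)CC(=O)O | intermediate
17 | acetic (13R)-2β-acetoxylabd-8(17)-en-15-oic anhydride | C=C1CC[C@H]2C(C)(C)C[C@@H](OC(C)=O)C[C@]2(C)[C@H]1CC[C@@H](C)CC(=O)OC(C)=O | intermediate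
18 | (2R,5S,9S,10S,13R)-2β-acetoxylabd-8(17)-en-15-oic acid | C=C1CC[C@H]2C(C)(C)C[C@@H](OC(C)=O)C[C@]2(C)[C@H]1CC[C@@H](C)CC(=O)O | target

**Step count:** 11 steps in total. The longest linear sequence is 10 steps (1 → 18 through steps 1, 2 and 4–11); from verbenone 4 it is 9 steps.

**Steps most likely to fail**

**1. Step 7.**
- What may go wrong: proton loss from the C4 cation may outrun ring closure, and the acid so released would strip the silyl group from the enol silane. Mukaiyama aldol closure of C3 onto C8 may compete. The ester carbonyl may sequester the silyl Lewis acid.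
- Fallback: it sets out from 7, comes back at 15, and splits the event into known operations.
  - Acetolytic opening of the cyclobutane of 7 (BF3·OEt2, Zn(OAc)2, Ac2O, CH2Cl2, rt), a known reaction of nopinones, should give the ring-opened diacetate F1.
  - In anhydrous HCO2H at rt the tertiary acetate ionises. The unchanged allyl group then serves as terminator of a classical cation–olefin cyclisation (chair, 6-endo, anti capture by formate) to give the equatorial 2α-formate F2.
  - Methanolysis (K2CO3, then NaOMe, MeOH) removes the formyl and enol acetyl groups and equilibrates C9, giving the 2α-hydroxy ketone F3.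
  - Wittig methylenation as in step 9 gives the 2α-hydroxy olefin F4, and oxidation (DMP, NaHCO3, CH2Cl2) gives the 2-ketone F5.
  - LiBH(s-Bu)3 at −78 °C then attacks from the α face to deliver 15. Here C2 and C8 are told apart by oxidation level instead of by the silyl shift.

**2. Step 4.**
- What may go wrong: SN2 attack by an enolate carbon flanked by the quaternary C10 may be too slow, so that proton transfer, attack on the ester of 3 or O-alkylation takes over.

**3. Step 6.**
- What may go wrong: intramolecular aldol addition of the C3 lithium enolate to the C8 ketone may be faster than silylation, and enolisation of the ester may consume base.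
- Fallback: it sets out from 7 and comes back at 10 without ever forming an enolate.
  - Ozonolysis (O3, CH2Cl2, −78 °C; Me2S) gives the aldehyde F6.
  - TMSCH2MgCl (THF, −78 °C) adds to the aldehyde only, giving the β-hydroxysilane F7.
  - Buffered DMP gives the β-ketosilane F8.
  - Its thermal Brook-type 1,3-shift of silicon from carbon to oxygen (toluene, 110 °C) gives 10 regiospecifically.

**Further compounds**
F1 | step 7 | methyl (3R)-5-[2-acetoxy-5-(2-acetoxypropan-2-yl)-6-allyl-6-methylcyclohex-2-en-1-yl]-3-methylpentanoate (C5, C9, C10 as in 7) | CC(=O)OC1=CC[C@@H](C(C)(C)OC(C)=O)[C@](C)(CC=C)[C@@H]1CC[C@@H](C)CC(=O)OC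
F2 | step 7 | methyl (13R)-8-acetoxy-2α-formyloxy-17-nor-9-epi-labd-7-en-15-oate | CC(=O)OC1=CC[C@H]2C(C)(C)C[C@H](OC=O)C[C@]2(C)[C@@H]1CC[C@@H](C)CC(=O)OC
F3 | step 7 | methyl (13R)-2α-hydroxy-8-oxo-17-norlabdan-15-oate | O=C1CC[C@H]2C(C)(C)C[C@H](O)C[C@]2(C)[C@H]1CC[C@@H](C)CC(=O)OC
F4 | step 7 | methyl (13R)-2α-hydroxylabd-8(17)-en-15-oate | C=C1CC[C@H]2C(C)(C)C[C@H](O)C[C@]2(C)[C@H]1CC[C@@H](C)CC(=O)OC
F5 | step 7 | methyl (13R)-2-oxolabd-8(17)-en-15-oate | C=C1CC[C@H]2C(C)(C)CC(=O)C[C@]2(C)[C@H]1CC[C@@H](C)CC(=O)OC
F6 | step 6 | methyl (3R)-3-methyl-5-[(1R,3S,4S,5S)-4,6,6-trimethyl-2-oxo-4-(2-oxoethyl)bicyclo[3.1.1]heptan-3-yl]pentanoate | C[C@@]1(CC=O)[C@H](CC[C@@H](C)CC(=O)OC)C(=O)[C@@H]2C[C@H]1C2(C)C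
F7 | step 6 | β-hydroxysilane from F6 (C2 carbinol epimers) | C[C@@]1(CC(O)C[Si](C)(C)C)[C@H](CC[C@@H](C)CC(=O)OC)C(=O)[C@@H]2C[C@H]1C2(C)C
F8 | step 6 | β-ketosilane, 4-(2-oxo-3-trimethylsilylpropyl) analogue of 8 | C[C@@]1(CC(=O)C[Si](C)(C)C)[C@H](CC[C@@H](C)CC(=O)OC)C(=O)[C@@H]2C[C@H]1C2(C)C
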